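(All runs are calculated for an exercise; noise was put on by code.)

Start from the slow fall. In the north-east run, which is this flask followed so far, starting material plus target sinks from 35.0% at 8.00 min to 6.80% at 30.0 min.

| setting | north-east | flask |
|---|---|---|
| starting material | 0.80 M | 0.80 M |
| protic impurity | 0.24 M | 0.240 M |
| remark | the very flask that is asked about, followed so far |  |
| time |  | 80 min |

north-east run (percent of the starting material charged)

| time / min | target / % | starting material / % |
|---|---|---|
| 0.417 | 27.3 | 41.4 |
| 2.00 | 45.9 | 12.4 |
| 8.00 | 27.4 | 7.6 |
| 30.0 | 5.5 | 1.3 |

(standard deviation of a reading: 0.5 percentage points)



- the best time, 80 min at the latest, for target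
- the amount of target, in percent of the starting material charged, at that time
- the first time at which target reaches 24%, in the same percent, in min

Take that fall in powers of ten, then run it back from the first reading, where the sum reads 68.7%:

decades lost = 0.712 in 22.0 min, so on these two readings one decade takes 30.9 min

sum read back to the start = 70.9%

So in the north-east run about a third of the charge leaves before the slow fall counts, as far as these readings tell. Compare the charges:

1 − protic impurity / starting material = 70.0%

Call this the free fraction: the part of the starting material charge left once the protic impurity has taken its own molar amount, one for one.

Now turn the settings of this flask, holding the others. Turn up the protic impurity: by hand, the free fraction falls and I scale the peak of target with it. Turn down the starting material: the same ratio rises, and the free fraction falls again. Turn the time: in the north-east run target reads 45.9% at 2.00 min but 5.5% at 30.0 min, so stop early and leave the 80 min allowed unused.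

For this flask I commit to a peak near that early reading, with 24% passed just before 0.417 min, since target already reads 27.3% there. The forecast gives 46% at 1.8 min and 24% at 0.35 min, reasoning of target and starting material that “the two appear to be in a fast equilibrium”.

This flask gives 47.4% at 1.79 min and passes 24% at 0.335 min.

    starting material + protic impurity → quenched substrate (k = 0.410 M⁻¹ s⁻¹)
    target → over-reaction product (k = 8.00 × 10⁻⁶ s⁻¹)
    starting material ⇌ target + released group (K = 2.20 M, k = 0.0200 s⁻¹)
    target ⇌ isomer of the product (K = 22.0, k = 0.00210 s⁻¹)

In this flask quenched substrate stands at 30.0% at 1.78 min, with protic impurity, the limiting reagent of that quench, at 0% of its own charge; the part of the charge outside the free fraction is 30.0%. Apply the free fraction to the neighbour flask with 0.41 M of protic impurity: it becomes 48.8%, which scales the best to 33.0%, and that neighbour flask gives 34.2%.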